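**Retrosynthetic overview**
1. The target is an oxidative dimer of one monomer, (2S,4R)-5-hydroxy-7,8-dimethoxyflavan-4-ol (10). The C6–C8'' bond is cut so that one molecule reacts as an oxidised, electrophilic phenol (aryloxy-λ3-iodane, an enolonium-type equivalent) and the other as the C6 nucleophile.
2. The C8a''–O5 ketal and the C4''=C4a'' enone follow in the same flask by loss of the 4''-OH of the oxidised half and capture by the neighbouring 5-OH.
3. 10 comes from the cis-flavan-4-ol 8 by Mitsunobu inversion, and 8 from the (S)-flavanone 7 by hydride reduction.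
4. 7 comes from chromone 5 and PhB(OH)2 by Pd-catalysed asymmetric conjugate addition (sets C2 and C2''); 5 comes from acetophenone 1 and DMF-DMA, then 5-O-demethylation.
5. Ring order: chromone pyranone → C2 stereocentre → flavan-4-ol → in the last step the dearomatised cyclohexadienone, the dihydrobenzofuran ketal and the 2H-pyran enone.

Assumption: 1 is taken as a catalogue compound (otherwise one Friedel–Crafts acetylation/ortho-demethylation from 1,2,3,5-tetramethoxybenzene); unprimed locants are the flavan-4-ol half, double-primed locants the dearomatised half.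

**Step 1**
Reactants: 1 2'-hydroxy-3',4',6'-trimethoxyacetophenone; 2 N,N-dimethylformamide dimethyl acetal
Product: 4 5,7,8-trimethoxy-4H-chromen-4-one, via enaminone 3 (not isolated)
Conditions: 2 (2 equiv), PhMe, 110 °C; then conc. HCl, CH2Cl2, rt
Reagents that add atoms: N,N-dimethylformamide dimethyl acetal (2) COC(OC)N(C)C
Why: Enaminone chromone synthesis: condensation at the acetyl CH3, then acid-promoted addition–elimination of the 2'-OH with loss of Me2NH closes the pyranone; no stereocentre.

**Step 2**
Reactants: 4 5,7,8-trimethoxy-4H-chromen-4-one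
Product: 5 5-hydroxy-7,8-dimethoxy-4H-chromen-4-one
Conditions: BCl3 (1.2 equiv), CH2Cl2, −78 → 0 °C; aq. NaHCO3
Reagents that add atoms: none
Why: Chelation-controlled Lewis-acid demethylation: BCl3 bridges the C4 carbonyl and the peri 5-OMe, so only that ether is cleaved, and it is done on the achiral chromone so no stereocentre is at risk.

**Step 3**
Reactants: 5 5-hydroxy-7,8-dimethoxy-4H-chromen-4-one; 6 phenylboronic acid
Product: 7 (2S)-5-hydroxy-7,8-dimethoxy-2-phenylchroman-4-one
Conditions: Pd(TFA)2 (5 mol %), (R)-t-BuPyOx (6 mol %), NH4PF6 (30 mol %), H2O (5 equiv), ClCH2CH2Cl, 60 °C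
Reagents that add atoms: phenylboronic acid (6) OB(O)c1ccccc1
Why: Pd(II)/pyridine-oxazoline asymmetric conjugate addition of an arylboronic acid to a chromone (air-, water- and phenol-tolerant); the (R)-ligand is chosen by analogy with cyclic enones so that aryl-Pd insertion on the enone face gives 2S, and water protonates the Pd enolate.

**Step 4**
Reactants: 7 (2S)-5-hydroxy-7,8-dimethoxy-2-phenylchroman-4-one
Product: 8 (2S,4S)-7,8-dimethoxy-2-phenylchromane-4,5-diol (2,4-cis)
Conditions: NaBH4 (2 equiv), MeOH/THF, −10 → 0 °C; pH 7 buffer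
Reagents that add atoms: none
Why: Substrate-controlled hydride reduction: axial attack on the half-chair with equatorial 2-phenyl gives the equatorial, 2,4-cis (4S) alcohol, and the low temperature suppresses base-induced ring opening that would racemise C2.

**Step 5**
Reactants: 8 (2S,4S)-7,8-dimethoxy-2-phenylchromane-4,5-diol
Product: 10 (2S,4R)-7,8-dimethoxy-2-phenylchromane-4,5-diol (2,4-trans), via trans-4-nitrobenzoate 9 (not isolated)
Conditions: PPh3, DIAD, 4-O2NC6H4CO2H, THF, 0 °C → rt; then LiOH, THF/H2O, 0 °C; aq. NH4Cl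
Reagents that add atoms: 4-nitrobenzoic acid O=C(O)c1ccc(cc1)[N+](=O)[O-]
Why: Mitsunobu inversion: the carboxylate displaces the activated benzylic oxygen with inversion to set 4R (an o-quinone-methide pathway would also add the acid axially, trans to the equatorial 2-phenyl), and saponification frees the trans alcohol.

**Step 6**
Reactants: 10 (2S,4R)-7,8-dimethoxy-2-phenylchromane-4,5-diol (two molecules)
Product: 13 6''-demethoxyneocalycopterone, via aryloxy-λ3-iodane 11 (not isolated), via coupled dienone 12 (not isolated)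
Conditions: PhI(OAc)2 (0.55 equiv), 4 Å MS, (CF3)2CHOH/CH2Cl2 (1:4), −40 → 0 °C
Reagents that add atoms: none
Why: Proposed new method: PhI(OAc)2 turns one molecule of 10 into aryloxy-iodane 11, a phenoxenium (enolonium-type) equivalent whose OMe-bearing para carbon C8'' is the most electron-poor site (C6'' is the electron-rich β-carbon of the 7''-enol ether), and C6 of a second, unoxidised molecule (its only free, phloroglucinol-type position) attacks there with loss of PhI/AcOH, joining two normally nucleophilic carbons to give dienone 12; 12 is a vinylogous hemiacetal (4''-OH γ to the enol-ether O1''), so it ionises in HFIP/AcOH to a pyranyl oxocarbenium that the neighbouring 5-OH traps at C8a'' (5-ring closure), leaving the C4''=C4a'' enone; C8''/C8a'' must be cis, and only the adduct with aryl on the face opposite the 2''-phenyl can close by axial, anomerically assisted attack with phenyl equatorial, which gives 8''S,8a''S (the C8'' epimer is expected as a separable minor product); closest known reaction types are Pummerer-ketone/usnic-acid ortho–para oxidative phenol coupling and iodane-mediated oxidative nucleophilic substitution at alkoxy-bearing arenol carbons.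

**Compound list**
1 | 2'-hydroxy-3',4',6'-trimethoxyacetophenone | CC(=O)c1c(O)c(OC)c(OC)cc1OC | starting material
2 | N,N-dimethylformamide dimethyl acetal | COC(OC)N(C)C | starting material
3 | (E)-3-(dimethylamino)-1-(2-hydroxy-3,4,6-trimethoxyphenyl)prop-2-en-1-one | CN(C)/C=C/C(=O)c1c(O)c(OC)c(OC)cc1OC | intermediate (not isolated)
4 | 5,7,8-trimethoxy-4H-chromen-4-one | COc1cc(OC)c2c(=O)ccoc2c1OC | intermediate
5 | 5-hydroxy-7,8-dimethoxy-4H-chromen-4-one | COc1cc(O)c2c(=O)ccoc2c1OC | intermediate
6 | phenylboronic acid | OB(O)c1ccccc1 | starting material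
7 | (2S)-5-hydroxy-7,8-dimethoxy-2-phenylchroman-4-one | O=C1C[C@@H](c2ccccc2)Oc2c(OC)c(OC)cc(O)c12 | intermediate
8 | (2S,4S)-7,8-dimethoxy-2-phenylchromane-4,5-diol (cis) | O[C@H]1C[C@@H](c2ccccc2)Oc2c(OC)c(OC)cc(O)c12 | intermediate
9 | (2S,4R)-5-hydroxy-7,8-dimethoxy-2-phenylchroman-4-yl 4-nitrobenzoate | O=C(O[C@@H]1C[C@@H](c2ccccc2)Oc2c(OC)c(OC)cc(O)c12)c1ccc(cc1)[N+](=O)[O-] | intermediate (not isolated)
10 | (2S,4R)-7,8-dimethoxy-2-phenylchromane-4,5-diol (trans) | O[C@@H]1C[C@@H](c2ccccc2)Oc2c(OC)c(OC)cc(O)c12 | intermediate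
11 | acetoxy(phenyl)-λ3-iodanyl ether of the 5-OH of 10 | CC(=O)OI(c1ccccc1)Oc1cc(OC)c(OC)c2O[C@H](c3ccccc3)C[C@@H](O)c12 | intermediate (not isolated)
12 | (2''S,4''R,8''S)-4''-hydroxy-7'',8''-dimethoxy-2''-phenyl-8''-[(2S,4R)-4,5-dihydroxy-7,8-dimethoxy-2-phenylchroman-6-yl]-3'',4''-dihydro-2''H-chromen-5''(8''H)-one | COC1=CC(=O)C2=C(O[C@H](c3ccccc3)C[C@H]2O)[C@]1(OC)c1c(OC)c(OC)c2O[C@H](c3ccccc3)C[C@@H](O)c2c1O | intermediate (not isolated)
13 | 6''-demethoxyneocalycopterone (2S,4R,2''S,8''S,8a''S) | COC1=CC(=O)C2=CC[C@@H](c3ccccc3)O[C@]23Oc2c4c(c(OC)c(OC)c2[C@]13OC)O[C@H](c1ccccc1)C[C@H]4O | target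

**Totals**
Total steps: 6. Longest linear sequence: 6 (the last step uses two molecules of 10).

**Steps most likely to fail**

Step 6 (oxidative dimerisation). Risks are attack at C6'' to give a 6,6''-biaryl, C–O coupling, low facial selectivity at C8'' and acid-triggered loss of the 4-OH. The fallback sets out from 10 and makes the coupling a hetero-coupling with the competing position blocked. NBS (1 equiv, CH2Cl2, −78 °C) brominates the only free ring position to give (2S,4R)-6-bromo-7,8-dimethoxy-2-phenylchromane-4,5-diol F1. PhI(OAc)2 in MeOH at 0 °C converts it into the isolable quinone monoketal (2S,4R)-6-bromo-4-hydroxy-7,8,8-trimethoxy-2-phenyl-3,4-dihydro-2H-chromen-5(8H)-one F2. F2 and one equivalent of 10 are combined with catalytic BF3·OEt2 in CH2Cl2/HFIP at −40 °C. C6 of 10 can then only substitute the ionised ketal carbon, and the 5-OH closes the ketal with loss of the 4''-OH, giving 6''-bromo-6''-demethoxyneocalycopterone F3. Pd(PPh3)4/Bu3SnH hydrodebromination of the α-bromo enone returns to the route at 13.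

Step 5 (Mitsunobu on a free o-hydroxybenzylic alcohol). Risks are elimination to the flav-3-ene, oligomerisation through the o-quinone methide and incomplete inversion. The fallback sets out from 8 and moves the inversion to the end, where no free phenol is left. The cis-diol 8 is dimerised under the step-6 conditions (its 4''-OH is lost in any case) to give 4-epi-6''-demethoxyneocalycopterone F4, which has a single hydroxyl group. Mitsunobu reaction with 4-nitrobenzoic acid gives the inverted 4-O-(4-nitrobenzoyl)-6''-demethoxyneocalycopterone F5. K2CO3/MeOH at 0 °C cleaves the ester and returns to the route at 13.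

Step 3 (asymmetric arylation of a chelating 5-hydroxychromone). Risks are catalyst sequestration by the peri-hydroxy ketone and eroded ee. The fallback sets out from 4 and reverses the order of arylation and demethylation. The same Pd/(R)-t-BuPyOx addition of 6 to the non-chelating trimethoxychromone 4 gives (2S)-5,7,8-trimethoxy-2-phenylchroman-4-one F6. BCl3 in CH2Cl2 at −78 °C then removes only the peri 5-O-methyl group (kept cold to avoid ring opening) and returns to the route at 7.

**Further compounds**
F1 | step 6 | (2S,4R)-6-bromo-7,8-dimethoxy-2-phenylchromane-4,5-diol | O[C@@H]1C[C@@H](c2ccccc2)Oc2c(OC)c(OC)c(Br)c(O)c12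
F2 | step 6 | (2S,4R)-6-bromo-4-hydroxy-7,8,8-trimethoxy-2-phenyl-3,4-dihydro-2H-chromen-5(8H)-one | COC1=C(Br)C(=O)C2=C(O[C@H](c3ccccc3)C[C@H]2O)C1(OC)OC
F3 | step 6 | 6''-bromo-6''-demethoxyneocalycopterone | COC1=C(Br)C(=O)C2=CC[C@@H](c3ccccc3)O[C@]23Oc2c4c(c(OC)c(OC)c2[C@]13OC)O[C@H](c1ccccc1)C[C@H]4O
F4 | step 5 | 4-epi-6''-demethoxyneocalycopterone (4S) | COC1=CC(=O)C2=CC[C@@H](c3ccccc3)O[C@]23Oc2c4c(c(OC)c(OC)c2[C@]13OC)O[C@H](c1ccccc1)C[C@@H]4O
F5 | step 5 | 4-O-(4-nitrobenzoyl)-6''-demethoxyneocalycopterone (4R) | COC1=CC(=O)C2=CC[C@@H](c3ccccc3)O[C@]23Oc2c4c(c(OC)c(OC)c2[C@]13OC)O[C@H](c1ccccc1)C[C@H]4OC(=O)c1ccc(cc1)[N+](=O)[O-]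
F6 | step 3 | (2S)-5,7,8-trimethoxy-2-phenylchroman-4-one | COc1cc(OC)c2c(c1OC)O[C@H](c1ccccc1)CC2=O
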